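## Analysis of the target

Compound 29 is an acyclic C30 carboxylic acid. Numbered from the carboxyl carbon, the main chain runs C1–C17. C2 carries an exocyclic double bond to a three-carbon arm (C1'–C3') that ends in a 3-substituted furan, C5 carries an isopropenyl group, and C6–C17 is a farnesyl-type triene (C7=C8 E, C11=C12 Z, C15=C16 as the prenyl terminus).

The furan is the only ring and C5 (R) the only stereocentre, so there is no relative configuration to control. One absolute configuration and three alkene geometries must each be set cleanly. C5 bears H, the isopropenyl carbon and two methylene groups (C4 and C6), with no heteroatom within reach. It therefore cannot come from a directed reduction or addition and needs either the chiral pool or an enantioselective C–C bond formation.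

The C2=C1' alkene has the carboxyl group cis to C2'. This is the angelate-type, less stable arrangement, which stabilised-ylide olefination does not deliver. The triene has a Z alkene in its middle, so all-E farnesyl building blocks are of no use and the chain must be assembled from a neryl unit.

The sensitive groups are the furan (acid, electrophiles, oxidants), the skipped polyene (acid-induced cyclisation, isomerisation of the Z alkene), the isopropenyl group (a competitor in any terminal-alkene reaction) and the enoate (conjugate addition, loss of geometry).

The strategy rests on the C3–C4 ethylene link. Read as a hydroborated vinyl group, it makes C5 the CH of a 1,4-diene bearing vinyl and isopropenyl. Such a CH is the γ-carbon of a linear E-allylic phosphate attacked in SN2' fashion by an isopropenyl nucleophile.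

## Retrosynthetic reasoning

**29 from 28.** The acid is carried as its ethyl ester 28 until the end, because a free carboxylic acid would interfere with the organometallic steps. Only the ester C–O bond is cut. The forward step is a basic hydrolysis mild enough to leave the Z-enoate, the furan and the polyene alone.

**28 from 16 and 26 (through 27).** The C2–C3 bond (sp2–sp3) is cut. This is where the chiral hydrocarbon half and the achiral furan–acrylate half meet, so the route becomes convergent. It is also the only cut that lets the awkward Z geometry be carried in ready-made: alkenyl iodide 26 couples with retention. The C3–C4 unit comes from the vinyl group of 16 by anti-Markovnikov hydroboration to alkylborane 27. The forward reaction must hydroborate the vinyl group and leave the isopropenyl group on the same carbon. The bicyclic dialkylborane usual for B-alkyl couplings reacts with 1,1-disubstituted terminal alkenes at least as readily as with monosubstituted ones, so it would not single out the vinyl group. A bis(secondary-alkyl)borane, which is far slower towards 1,1-disubstituted alkenes, is therefore specified, and 27 carries two 3-methylbutan-2-yl groups on boron.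

**26 from 25 from 24.** The C–I bond is traced to a C–Sn bond, and the stannane 25 to a syn addition of a tin hydride across ynoate 24, with tin at the α-carbon. Syn addition places the ester cis to the furylethyl chain, which is exactly the geometry 29 needs, and the two following steps are stereoretentive.

**24 from 22, 22 from 21, 21 from 18 and 19, 18 from 17.** The ester carbon is attached by acylation of acetylide 23. The terminal alkyne 22 comes from silyl alkyne 21. Compound 21 is cut between the furylmethyl carbon and the propargylic carbon, giving bromide 18 and the propargyl anion equivalent 20 made from 19. Bromide 18 comes from commercial furan-3-ylmethanol 17, so the furan is bought and not built.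

**16 from 14 and 15 (key disconnection).** The bond between C3 of 16 and the isopropenyl carbon is cut with allylic transposition. This converts the branched, chiral tetraene into the linear, achiral E-allylic phosphate 14 and the commercial boronate 15. The cut is made here and not at the C3–C4 bond of 16 or at its vinyl group. An E-1,2-disubstituted allylic phosphate is the best-behaved substrate class for copper-catalysed enantioselective SN2' alkenylation, and the vinyl group that results is the handle needed later. The forward step must give the branched product, one enantiomer, and touch none of the three trisubstituted alkenes.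

**14 from 13 from 12, 12 from 10 and 11.** Phosphate 14 is the ester of allylic alcohol 13. The E alkene of 13 is traced to the alkyne of 12, because hydroxyl-directed trans-reduction of a propargylic alcohol is stereospecific. Enynol 12 is cut at the sp–sp3 bond between C3 and C4, giving allylic bromide 10 and propargyl alcohol 11. The skipped pattern is thus assembled without any base-labile carbonyl intermediate.

**10 from 9 from 8.** These are functional-group changes (bromide from alcohol, alcohol from ester) on the C15 chain.

**8 from 7 from 5, 5 from 2 and 3, 2 from 1.** The C3–methyl bond of ester 8 is cut to the Z-enol phosphate 7, because substitution by a methyl cuprate with retention turns a chelation-controlled enolate geometry into the 2E trisubstituted alkene. Keto ester 5 is cut at C4–C5 into neryl bromide 2 and the dianion 4 of ethyl acetoacetate 3. The 6Z alkene is bought with nerol 1.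

## Alternatives that were turned down

**Alternative 1: furan closed last by ring-closing metathesis.**
- Disconnection: the bond between furan carbons 3 and 4.
- Forward key step: the open-chain allyl methyl mixed acetal A2 of a 2-substituted acrolein undergoes ring-closing metathesis to a 2-methoxy-2,5-dihydrofuran. Mild acid in the same pot removes the methoxy group and gives the methyl ester A1 of the target acid.
- For: the electron-rich furan is absent during every earlier step. On this point the alternative is stronger than the chosen route, where the furan must survive an organolithium, an iodination and two palladium steps.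
- Against: it takes apart the one piece of the molecule that can be bought whole (17). It adds steps for the enal and the mixed acetal. It exposes a metathesis catalyst to a substrate with six further C=C bonds, among them the isopropenyl group and the enoate. It carries an acid-labile acetal through a long linear sequence.
- Comparison: it says nothing about C5 or about the Z-enoate, which would still need the chemistry of the chosen route. The chosen strategy spends its key step on the only stereocentre.

**Alternative 2: Johnson–Claisen rearrangement of a Baylis–Hillman alcohol.**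
- Disconnection: the C3–C4 bond next to the acrylate.
- Forward key step: the racemic allylic alcohol A4, heated with an orthoacetate and a trace of weak acid, forms a ketene acetal that rearranges sigmatropically to the Z-alkylidene glutarate A3.
- For: cheap, free of tin and palladium, and the chair transition state favours the required Z geometry for an alkyl-substituted carbinol. For the enoate alone it is as strong as, and cheaper than, the hydrostannation–iodination–coupling sequence.
- Against: the geometry comes from a conformational preference and is not stereospecific, so some E isomer must be expected. More seriously, A3 is achiral. Its saturated ester carbon would have to become C5 of 29, carrying isopropenyl and the triene chain. That means differentiating two esters and then performing an enantioselective C–C construction of the same kind as the chosen key step, but later and in the presence of the furan and the enoate.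
- Comparison: it solves the easier problem first and defers the hard one. The chosen route sets C5 on a simple hydrocarbon and joins the enoate afterwards in one convergent step.

**Alternative 3: neryl sulfone anion alkylated by a limonene-derived allylic bromide.**
- Disconnection: the C9–C10 bond of 29, between the two allylic methylene carbons of the triene.
- Forward key step: the sulfone A6, deprotonated by an alkyllithium at low temperature, displaces bromide from the E-allylic bromide A7 to give sulfone A5 as both epimers at the sulfone carbon.
- For: C5 comes from the chiral pool. The R centre of (R)-limonene A8 maps directly onto C5, so enantiopurity does not depend on a catalyst. This is stronger than the chosen route on that point. Sulfone alkylation is robust and the Z alkene again comes from nerol 1.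
- Against: A7 needs a selective cleavage of the ring alkene of A8 beside the isopropenyl group, ketalisation, an E-selective olefination, reduction and bromination. Reductive removal of an allylic sulfone can shift or scramble the neighbouring Z alkene. The methyl ketone left after deprotection must still be converted into the Z-alkylidene acid with the furylethyl arm, which needs a regio- and geometry-defined enol derivative and a carbonylation, or a longer detour.
- Comparison: the sequence is longer and its weakest steps come at the end. The chosen route gives up the chiral-pool guarantee. In return it has a short, catalytic entry to C5, stereospecific construction of every alkene, and a convergent finish.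

Key step: step 10

Remark: the antipode of the chiral imidazolinium sulfonate that gives (3S)-16 is assigned from the accepted stereochemical model of this catalyst class; if the sense proved opposite, the mirror-image salt would be used with no other change.

## Route

**Step 1**
Reactants: 1 nerol
Product: 2 neryl bromide, (2Z)-1-bromo-3,7-dimethylocta-2,6-diene
Conditions: PBr3 (0.4 equiv), pyridine (cat.), Et2O, −20 → 0 °C; used crude
Reagents that add atoms: phosphorus tribromide, BrP(Br)Br
Why: Bromination of a primary allylic alcohol through its phosphite ester with SN2 displacement by bromide; low temperature in ether should keep the allyl system from ionising, so the Z geometry and the linear skeleton are retained.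

**Step 2**
Reactants: 2 neryl bromide; 3 ethyl acetoacetate
Product: 5 ethyl (6Z)-7,11-dimethyl-3-oxododeca-6,10-dienoate, via acetoacetate dianion 4 (not isolated)
Conditions: 3, NaH, THF, 0 °C; n-BuLi, 0 °C; then 2, 0 °C → 23 °C; cold 1 M HCl quench
Reagents that add atoms: none
Why: γ-Alkylation of a β-keto ester dianion: the more basic terminal carbanion of 4 attacks the primary allylic bromide in SN2 fashion, and the neryl alkene is not involved.

**Step 3**
Reactants: 5 ethyl (6Z)-7,11-dimethyl-3-oxododeca-6,10-dienoate
Product: 7 ethyl (2Z,6Z)-3-[(diethoxyphosphoryl)oxy]-7,11-dimethyldodeca-2,6,10-trienoate, via sodium enolate 6 (not isolated)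
Conditions: NaH, Et2O, 0 °C; ClP(O)(OEt)2, 0 → 23 °C
Reagents that add atoms: diethyl chlorophosphate, CCOP(=O)(Cl)OCC
Why: In ether the sodium enolate is the chelated Z-enolate, and O-phosphorylation should fix it as the Z-enol phosphate with ester and phosphate cis (enol phosphate formation from a β-keto ester).

**Step 4**
Reactants: 7 ethyl (2Z,6Z)-3-[(diethoxyphosphoryl)oxy]-7,11-dimethyldodeca-2,6,10-trienoate
Product: 8 ethyl (2E,6Z)-3,7,11-trimethyldodeca-2,6,10-trienoate
Conditions: Me2CuLi (from CuI and 2 MeLi), Et2O, −78 → −45 °C
Reagents that add atoms: lithium dimethylcuprate, [Li+].C[Cu-]C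
Why: Cuprate substitution of a β-phosphoryloxy enoate proceeds with retention, so methyl takes the place of the phosphate cis to the ester and the 2E trisubstituted alkene should result; the low temperature suppresses a second conjugate addition.

**Step 5**
Reactants: 8 ethyl (2E,6Z)-3,7,11-trimethyldodeca-2,6,10-trienoate
Product: 9 (2E,6Z)-3,7,11-trimethyldodeca-2,6,10-trien-1-ol, (2E,6Z)-farnesol
Conditions: i-Bu2AlH (2.2 equiv), CH2Cl2, −78 → 0 °C; aq. potassium sodium tartrate
Reagents that add atoms: none
Why: 1,2-Reduction of a conjugated ester to the allylic alcohol by an aluminium hydride; the alkenes are untouched.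

**Step 6**
Reactants: 9 (2E,6Z)-farnesol
Product: 10 (2E,6Z)-1-bromo-3,7,11-trimethyldodeca-2,6,10-triene
Conditions: PBr3 (0.4 equiv), pyridine (cat.), Et2O, −10 → 0 °C; used crude
Reagents that add atoms: phosphorus tribromide, BrP(Br)Br
Why: Same allylic bromination as in step 1, at the primary carbon without allylic shift.

**Step 7**
Reactants: 10 (2E,6Z)-1-bromo-3,7,11-trimethyldodeca-2,6,10-triene; 11 propargyl alcohol
Product: 12 (5E,9Z)-6,10,14-trimethylpentadeca-5,9,13-trien-2-yn-1-ol
Conditions: 11 (1.5 equiv), CuI (10 mol %), K2CO3, n-Bu4NCl, DMF, 23 °C
Reagents that add atoms: none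
Why: Copper-catalysed allylation of a terminal alkyne: the copper acetylide formed under carbonate displaces the primary allylic bromide at its unsubstituted terminus, since attack at the fully substituted γ-carbon is disfavoured; the free hydroxyl is tolerated.

**Step 8**
Reactants: 12 (5E,9Z)-6,10,14-trimethylpentadeca-5,9,13-trien-2-yn-1-ol
Product: 13 (2E,5E,9Z)-6,10,14-trimethylpentadeca-2,5,9,13-tetraen-1-ol
Conditions: LiAlH4, THF, 0 → 45 °C; aqueous work-up
Reagents that add atoms: none
Why: Hydroxyl-directed trans-hydroalumination of a propargylic alcohol; protonolysis of the alkenylaluminate should give only the E-allylic alcohol, and isolated trisubstituted alkenes do not react with LiAlH4.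

**Step 9**
Reactants: 13 (2E,5E,9Z)-6,10,14-trimethylpentadeca-2,5,9,13-tetraen-1-ol
Product: 14 diethyl (2E,5E,9Z)-6,10,14-trimethylpentadeca-2,5,9,13-tetraen-1-yl phosphate
Conditions: ClP(O)(OEt)2, Et3N, DMAP (cat.), CH2Cl2, 0 °C
Reagents that add atoms: diethyl chlorophosphate, CCOP(=O)(Cl)OCC
Why: O-Phosphorylation of a primary allylic alcohol under nucleophilic catalysis.

**Step 10**
Reactants: 14 diethyl (2E,5E,9Z)-6,10,14-trimethylpentadeca-2,5,9,13-tetraen-1-yl phosphate; 15 isopropenylboronic acid pinacol ester
Product: 16 (3S,5E,9Z)-6,10,14-trimethyl-3-(prop-1-en-2-yl)pentadeca-1,5,9,13-tetraene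
Conditions: 15 (2 equiv), CuCl (5 mol %), chiral 4,5-diphenylimidazolinium salt with an N-(2-sulfonatoaryl) and an N-(2,6-dialkylaryl) group (5.5 mol %), NaOMe (1.5 equiv), THF, 22 → 50 °C
Reagents that add atoms: none
Why: NaOMe frees the carbene from the imidazolinium salt and turns CuCl into a carbene–copper methoxide, to which the methoxide-activated boronate 15 hands over its isopropenyl group (boron-to-copper transmetalation at monovalent copper). The alkenylcopper binds the E-alkene of 14 anti to the phosphate, oxidative addition with allylic transposition gives a trivalent copper σ-allyl species at the γ-carbon, and reductive elimination forms the C3–C(isopropenyl) bond. The closest known reaction type is the copper–N-heterocyclic-carbene-catalysed enantioselective SN2' substitution of E-1,2-disubstituted allylic phosphates by alkenyl–B(pin) reagents, 1,1-disubstituted alkenylboron reagents and alkyl-substituted phosphates included. No ring is closed. The new stereocentre C3 is set by the catalyst alone: the sulfonate arm holds a sodium ion that binds the phosphate and fixes the alkene under the chiral carbene, so one enantioface of the γ-carbon is alkenylated, and the antipode of the ligand is chosen for 3S. The step needs γ- over α-attack, which the bulky carbene–copper alkenyl and the unhindered γ-CH secure, and face selectivity, which depends on 14 being a single E isomer (hence the stereospecific trans-reduction in step 8). It also needs chemoselectivity, which is secured because only the alkene next to the leaving group can undergo the addition and the three trisubstituted alkenes are inert. The doubly allylic C3–H of 16 is not acidic enough for methoxide to move the double bonds into conjugation.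

**Step 11**
Reactants: 17 furan-3-ylmethanol
Product: 18 3-(bromomethyl)furan
Conditions: PBr3 (0.4 equiv), pyridine (cat.), Et2O, 0 °C; kept cold in solution and used at once
Reagents that add atoms: phosphorus tribromide, BrP(Br)Br
Why: Bromination of a primary, benzylic-type alcohol; the product is labile and is therefore not stored.

**Step 12**
Reactants: 18 3-(bromomethyl)furan; 19 trimethyl(prop-1-yn-1-yl)silane
Product: 21 [4-(furan-3-yl)but-1-yn-1-yl]trimethylsilane, via lithiated silylpropyne 20 (not isolated)
Conditions: 19, n-BuLi, THF, −78 °C; then 18, −78 → 0 °C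
Reagents that add atoms: none
Why: Lithiated 1-silylpropyne is a propargyl anion equivalent that alkylates at its CH2 terminus, because the silyl group blocks the alkyne end and disfavours allene formation; SN2 on the reactive furylmethyl bromide.

**Step 13**
Reactants: 21 [4-(furan-3-yl)but-1-yn-1-yl]trimethylsilane
Product: 22 3-(but-3-yn-1-yl)furan
Conditions: K2CO3 (cat.), MeOH, 23 °C; careful concentration (volatile)
Reagents that add atoms: none
Why: Methanolysis of the alkynyl C–Si bond under catalytic carbonate.

**Step 14**
Reactants: 22 3-(but-3-yn-1-yl)furan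
Product: 24 ethyl 5-(furan-3-yl)pent-2-ynoate, via lithium acetylide 23 (not isolated)
Conditions: n-BuLi (1.0 equiv), THF, −78 °C; ClCO2Et, −78 → 0 °C
Reagents that add atoms: ethyl chloroformate, CCOC(=O)Cl
Why: The terminal alkyne is far more acidic than the furan C–H bonds, so one equivalent of base gives only the acetylide, which is C-acylated by the chloroformate.

**Step 15**
Reactants: 24 ethyl 5-(furan-3-yl)pent-2-ynoate
Product: 25 ethyl (2E)-5-(furan-3-yl)-2-(tributylstannyl)pent-2-enoate
Conditions: Bu3SnH, Pd(PPh3)4 (2 mol %), THF, 0 → 23 °C
Reagents that add atoms: tributyltin hydride, CCCC[SnH](CCCC)CCCC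
Why: Palladium-catalysed hydrostannation of an ynoate: syn addition with tin at the α-carbon and hydride at the β-carbon, so the ester and the furylethyl chain should end up cis.

**Step 16**
Reactants: 25 ethyl (2E)-5-(furan-3-yl)-2-(tributylstannyl)pent-2-enoate
Product: 26 ethyl (2E)-5-(furan-3-yl)-2-iodopent-2-enoate
Conditions: I2 (1.05 equiv), CH2Cl2, 0 °C, dark
Reagents that add atoms: iodine, II
Why: Iododestannylation (ipso substitution at the C–Sn bond) with retention of alkene geometry; at 0 °C with one equivalent it should be much faster than iodination of the furan.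

**Step 17**
Reactants: 16 (3S,5E,9Z)-6,10,14-trimethyl-3-(prop-1-en-2-yl)pentadeca-1,5,9,13-tetraene; 26 ethyl (2E)-5-(furan-3-yl)-2-iodopent-2-enoate
Product: 28 ethyl (2Z,5R,7E,11Z)-2-[3-(furan-3-yl)propylidene]-8,12,16-trimethyl-5-(prop-1-en-2-yl)heptadeca-7,11,15-trienoate, via alkyldisiamylborane 27 (not isolated)
Conditions: disiamylborane [bis(3-methylbutan-2-yl)borane, from BH3·THF and 2-methylbut-2-ene] (1.2 equiv), THF, 0 → 23 °C; then 26, PdCl2(dppf) (10 mol %), AsPh3, Cs2CO3, DMF/THF/H2O, 23 °C
Reagents that add atoms: none
Why: Disiamylborane, unlike 9-BBN, reacts much more slowly with 1,1-disubstituted than with monosubstituted alkenes, so anti-Markovnikov hydroboration should take place at the vinyl group only. The primary alkyl group of 27 then transfers, in preference to the two secondary groups, in a B-alkyl Suzuki–Miyaura coupling that replaces iodine with retention and so fixes the Z-enoate; the stereocentre is not touched (its descriptor changes to R only because the vinyl group has become a CH2CH2 chain).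

**Step 18**
Reactants: 28 ethyl (2Z,5R,7E,11Z)-2-[3-(furan-3-yl)propylidene]-8,12,16-trimethyl-5-(prop-1-en-2-yl)heptadeca-7,11,15-trienoate
Product: 29 (2Z,5R,7E,11Z)-2-[3-(furan-3-yl)propylidene]-8,12,16-trimethyl-5-(prop-1-en-2-yl)heptadeca-7,11,15-trienoic acid
Conditions: LiOH, THF/MeOH/H2O, 23 → 40 °C; then 1 M HCl to pH 4, 0 °C
Reagents that add atoms: lithium hydroxide, [Li+].[OH-]
Why: Saponification by acyl–oxygen cleavage; the moderate temperature and the acidification only to pH 4 should spare the enoate geometry, the furan and the polyene.

## Compound list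

1 | nerol, (2Z)-3,7-dimethylocta-2,6-dien-1-ol | OC/C=C(/C)CCC=C(C)C | starting material
2 | neryl bromide, (2Z)-1-bromo-3,7-dimethylocta-2,6-diene | BrC/C=C(/C)CCC=C(C)C | intermediate
3 | ethyl acetoacetate | CCOC(=O)CC(C)=O | starting material
4 | sodium lithium dianion of ethyl acetoacetate | C=C([O-])C=C([O-])OCC.[Na+].[Li+] | intermediate (not isolated)
5 | ethyl (6Z)-7,11-dimethyl-3-oxododeca-6,10-dienoate | CCOC(=O)CC(=O)CC/C=C(/C)CCC=C(C)C | intermediate
6 | sodium (Z)-enolate of 5 | CCOC(=O)/C=C(\[O-])CC/C=C(/C)CCC=C(C)C.[Na+] | intermediate (not isolated)
7 | ethyl (2Z,6Z)-3-[(diethoxyphosphoryl)oxy]-7,11-dimethyldodeca-2,6,10-trienoate | CCOC(=O)/C=C(\OP(=O)(OCC)OCC)CC/C=C(/C)CCC=C(C)C | intermediate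
8 | ethyl (2E,6Z)-3,7,11-trimethyldodeca-2,6,10-trienoate | CCOC(=O)/C=C(\C)CC/C=C(/C)CCC=C(C)C | intermediate
9 | (2E,6Z)-3,7,11-trimethyldodeca-2,6,10-trien-1-ol | OC/C=C(\C)CC/C=C(/C)CCC=C(C)C | intermediate
10 | (2E,6Z)-1-bromo-3,7,11-trimethyldodeca-2,6,10-triene | BrC/C=C(\C)CC/C=C(/C)CCC=C(C)C | intermediate
11 | propargyl alcohol, prop-2-yn-1-ol | OCC#C | starting material
12 | (5E,9Z)-6,10,14-trimethylpentadeca-5,9,13-trien-2-yn-1-ol | OCC#CC/C=C(\C)CC/C=C(/C)CCC=C(C)C | intermediate
13 | (2E,5E,9Z)-6,10,14-trimethylpentadeca-2,5,9,13-tetraen-1-ol | OC/C=C/C/C=C(\C)CC/C=C(/C)CCC=C(C)C | intermediate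
14 | diethyl (2E,5E,9Z)-6,10,14-trimethylpentadeca-2,5,9,13-tetraen-1-yl phosphate | CCOP(=O)(OCC)OC/C=C/C/C=C(\C)CC/C=C(/C)CCC=C(C)C | intermediate
15 | isopropenylboronic acid pinacol ester, 4,4,5,5-tetramethyl-2-(prop-1-en-2-yl)-1,3,2-dioxaborolane | CC(=C)B1OC(C)(C)C(C)(C)O1 | starting material
16 | (3S,5E,9Z)-6,10,14-trimethyl-3-(prop-1-en-2-yl)pentadeca-1,5,9,13-tetraene | C=C(C)[C@@H](C/C=C(\C)CC/C=C(/C)CCC=C(C)C)C=C | intermediate
17 | furan-3-ylmethanol | OCc1ccoc1 | starting material
18 | 3-(bromomethyl)furan | BrCc1ccoc1 | intermediate
19 | trimethyl(prop-1-yn-1-yl)silane | CC#C[Si](C)(C)C | starting material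
20 | [3-(trimethylsilyl)prop-2-yn-1-yl]lithium | [Li]CC#C[Si](C)(C)C | intermediate (not isolated)
21 | [4-(furan-3-yl)but-1-yn-1-yl]trimethylsilane | C[Si](C)(C)C#CCCc1ccoc1 | intermediate
22 | 3-(but-3-yn-1-yl)furan | C#CCCc1ccoc1 | intermediate
23 | [4-(furan-3-yl)but-1-yn-1-yl]lithium | [Li]C#CCCc1ccoc1 | intermediate (not isolated)
24 | ethyl 5-(furan-3-yl)pent-2-ynoate | CCOC(=O)C#CCCc1ccoc1 | intermediate
25 | ethyl (2E)-5-(furan-3-yl)-2-(tributylstannyl)pent-2-enoate | CCOC(=O)/C(=C\CCc1ccoc1)[Sn](CCCC)(CCCC)CCCC | intermediate
26 | ethyl (2E)-5-(furan-3-yl)-2-iodopent-2-enoate | CCOC(=O)/C(I)=C\CCc1ccoc1 | intermediate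
27 | bis(3-methylbutan-2-yl)[(3R,5E,9Z)-6,10,14-trimethyl-3-(prop-1-en-2-yl)pentadeca-5,9,13-trien-1-yl]borane | C=C(C)[C@@H](C/C=C(\C)CC/C=C(/C)CCC=C(C)C)CCB(C(C)C(C)C)C(C)C(C)C | intermediate (not isolated)
28 | ethyl (2Z,5R,7E,11Z)-2-[3-(furan-3-yl)propylidene]-8,12,16-trimethyl-5-(prop-1-en-2-yl)heptadeca-7,11,15-trienoate | C=C(C)[C@@H](C/C=C(\C)CC/C=C(/C)CCC=C(C)C)CC/C(=C/CCc1ccoc1)C(=O)OCC | intermediate
29 | (2Z,5R,7E,11Z)-2-[3-(furan-3-yl)propylidene]-8,12,16-trimethyl-5-(prop-1-en-2-yl)heptadeca-7,11,15-trienoic acid | C=C(C)[C@@H](C/C=C(\C)CC/C=C(/C)CCC=C(C)C)CC/C(=C/CCc1ccoc1)C(=O)O | target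

## Step count and least certain steps

Total step count: 18. Longest linear sequence: 12 steps (steps 1–10, 17 and 18, from nerol 1). The iodoenoate branch (steps 11–16) has 6 steps.

**Step 10 (key step).** The most likely failures are slow boron-to-copper transfer of the 1,1-disubstituted alkenyl group, which would let linear (α) substitution or methoxide attack compete, and incomplete enantioface discrimination on a purely aliphatic phosphate. The fallback sets out from bromide 10 and comes back at 16. It sets the centre with a chiral auxiliary instead of a catalyst. (4R)-4-Benzyl-1,3-oxazolidin-2-one is N-acylated (n-BuLi, 3-methylbut-2-enoyl chloride) to (4R)-4-benzyl-3-(3-methylbut-2-enoyl)-1,3-oxazolidin-2-one F1. Its sodium dienolate (NaN(SiMe3)2, THF, −78 °C) is alkylated at the α-carbon by 10, anti to the benzyl group and with deconjugation (Evans alkylation), to give (4R)-4-benzyl-3-[(2R,4E,8Z)-5,9,13-trimethyl-2-(prop-1-en-2-yl)tetradeca-4,8,12-trienoyl]-1,3-oxazolidin-2-one F2. LiBH4 removes the auxiliary and gives (2R,4E,8Z)-5,9,13-trimethyl-2-(prop-1-en-2-yl)tetradeca-4,8,12-trien-1-ol F3. Buffered Dess–Martin oxidation gives (2R,4E,8Z)-5,9,13-trimethyl-2-(prop-1-en-2-yl)tetradeca-4,8,12-trienal F4. Non-basic Takai–Lombardo methylenation (Zn, CH2Br2, TiCl4) is chosen because the aldehyde is prone to epimerisation and conjugation, and it converts F4 into 16.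

**Step 17.** Two things may go wrong: incomplete discrimination between the vinyl and isopropenyl groups in the hydroboration, and sluggish transfer of the alkyl group from the hindered borane to palladium, which would leave the iodide to be reduced. The fallback sets out from 16 and comes back at 28, replacing the boron coupling by a zinc coupling. After the same hydroboration, 27 is oxidised in the flask (NaOH, H2O2) to (3S,5E,9Z)-6,10,14-trimethyl-3-(prop-1-en-2-yl)pentadeca-5,9,13-trien-1-ol F5, which can be purified from any regioisomer. PPh3, I2 and imidazole give (3S,5E,9Z)-1-iodo-6,10,14-trimethyl-3-(prop-1-en-2-yl)pentadeca-5,9,13-triene F6. LiCl-promoted zinc insertion (Zn dust, THF) gives iodo[(3S,5E,9Z)-6,10,14-trimethyl-3-(prop-1-en-2-yl)pentadeca-5,9,13-trien-1-yl]zinc F7. Negishi coupling with 26 under PdCl2(dppf) then gives 28.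

**Step 7.** Partial attack of the copper acetylide at the substituted allyl terminus (SN2' product), or erosion of the 2E geometry through an allylcopper species, would contaminate 12. The fallback sets out from 10 and comes back at 12, using an uncatalysed SN2 alkylation of a lithium acetylide. Commercial 2-(prop-2-yn-1-yloxy)oxane is deprotonated (n-BuLi, THF/DMPU, −78 °C) and alkylated by 10 to give 2-{[(5E,9Z)-6,10,14-trimethylpentadeca-5,9,13-trien-2-yn-1-yl]oxy}oxane F8. Pyridinium p-toluenesulfonate in MeOH removes the acetal and gives 12.

**Step 12.** Bromide 18 may decompose or polymerise before or during the alkylation, and the anion 20 may react in part through its allenyl form. The fallback sets out from 17 and comes back at 22, avoiding any furylmethyl halide. Oxidation with MnO2 gives furan-3-carbaldehyde F9. Wittig reaction with Ph3P=CHCO2Et gives ethyl (2E)-3-(furan-3-yl)prop-2-enoate F10. Conjugate reduction (NaBH4, NiCl2·6H2O, EtOH, 0 °C) gives ethyl 3-(furan-3-yl)propanoate F11. Half-reduction with i-Bu2AlH at −78 °C gives 3-(furan-3-yl)propanal F12. Ohira–Bestmann homologation (dimethyl (1-diazo-2-oxopropyl)phosphonate, K2CO3, MeOH) gives 22.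

## Further compounds

F1 | step 10 | (4R)-4-benzyl-3-(3-methylbut-2-enoyl)-1,3-oxazolidin-2-one | CC(C)=CC(=O)N1[C@H](Cc2ccccc2)COC1=O
F2 | step 10 | (4R)-4-benzyl-3-[(2R,4E,8Z)-5,9,13-trimethyl-2-(prop-1-en-2-yl)tetradeca-4,8,12-trienoyl]-1,3-oxazolidin-2-one | C=C(C)[C@@H](C/C=C(\C)CC/C=C(/C)CCC=C(C)C)C(=O)N1[C@H](Cc2ccccc2)COC1=O
F3 | step 10 | (2R,4E,8Z)-5,9,13-trimethyl-2-(prop-1-en-2-yl)tetradeca-4,8,12-trien-1-ol | C=C(C)[C@@H](C/C=C(\C)CC/C=C(/C)CCC=C(C)C)CO
F4 | step 10 | (2R,4E,8Z)-5,9,13-trimethyl-2-(prop-1-en-2-yl)tetradeca-4,8,12-trienal | C=C(C)[C@@H](C/C=C(\C)CC/C=C(/C)CCC=C(C)C)C=O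
F5 | step 17 | (3S,5E,9Z)-6,10,14-trimethyl-3-(prop-1-en-2-yl)pentadeca-5,9,13-trien-1-ol | C=C(C)[C@@H](C/C=C(\C)CC/C=C(/C)CCC=C(C)C)CCO
F6 | step 17 | (3S,5E,9Z)-1-iodo-6,10,14-trimethyl-3-(prop-1-en-2-yl)pentadeca-5,9,13-triene | C=C(C)[C@@H](C/C=C(\C)CC/C=C(/C)CCC=C(C)C)CCI
F7 | step 17 | iodo[(3S,5E,9Z)-6,10,14-trimethyl-3-(prop-1-en-2-yl)pentadeca-5,9,13-trien-1-yl]zinc | C=C(C)[C@@H](C/C=C(\C)CC/C=C(/C)CCC=C(C)C)CC[Zn]I
F8 | step 7 | 2-{[(5E,9Z)-6,10,14-trimethylpentadeca-5,9,13-trien-2-yn-1-yl]oxy}oxane | C(OC1CCCCO1)C#CC/C=C(\C)CC/C=C(/C)CCC=C(C)C
F9 | step 12 | furan-3-carbaldehyde | O=Cc1ccoc1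
F10 | step 12 | ethyl (2E)-3-(furan-3-yl)prop-2-enoate | CCOC(=O)/C=C/c1ccoc1
F11 | step 12 | ethyl 3-(furan-3-yl)propanoate | CCOC(=O)CCc1ccoc1
F12 | step 12 | 3-(furan-3-yl)propanal | O=CCCc1ccoc1
A1 | alternative 1 | methyl (2Z,5R,7E,11Z)-2-[3-(furan-3-yl)propylidene]-8,12,16-trimethyl-5-(prop-1-en-2-yl)heptadeca-7,11,15-trienoate | C=C(C)[C@@H](C/C=C(\C)CC/C=C(/C)CCC=C(C)C)CC/C(=C/CCc1ccoc1)C(=O)OC
A2 | alternative 1 | methyl (2Z,5R,7E,11Z)-2-{4-[methoxy(prop-2-en-1-yloxy)methyl]pent-4-en-1-ylidene}-8,12,16-trimethyl-5-(prop-1-en-2-yl)heptadeca-7,11,15-trienoate (both acetal epimers) | C=C(C)[C@@H](C/C=C(\C)CC/C=C(/C)CCC=C(C)C)CC/C(=C/CCC(=C)C(OC)OCC=C)C(=O)OC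
A3 | alternative 2 | 5-ethyl 1-methyl (2Z)-2-[3-(furan-3-yl)propylidene]pentanedioate | CCOC(=O)CC/C(=C/CCc1ccoc1)C(=O)OC
A4 | alternative 2 | methyl 2-[3-(furan-3-yl)-1-hydroxypropyl]prop-2-enoate (racemic) | C=C(C(=O)OC)C(O)CCc1ccoc1
A5 | alternative 3 | 2-methyl-2-[(3R,5E,9Z)-6,10,14-trimethyl-8-(phenylsulfonyl)-3-(prop-1-en-2-yl)pentadeca-5,9,13-trien-1-yl]-1,3-dioxolane (both epimers at the sulfone carbon) | C=C(C)[C@@H](C/C=C(\C)CC(/C=C(/C)CCC=C(C)C)S(=O)(=O)c1ccccc1)CCC1(C)OCCO1
A6 | alternative 3 | {[(2Z)-3,7-dimethylocta-2,6-dien-1-yl]sulfonyl}benzene | CC(C)=CCC/C(C)=C\CS(=O)(=O)c1ccccc1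
A7 | alternative 3 | 2-[(3R,5E)-7-bromo-6-methyl-3-(prop-1-en-2-yl)hept-5-en-1-yl]-2-methyl-1,3-dioxolane | C=C(C)[C@@H](C/C=C(\C)CBr)CCC1(C)OCCO1
A8 | alternative 3 | (R)-limonene, (4R)-1-methyl-4-(prop-1-en-2-yl)cyclohex-1-ene | CC1=CC[C@@H](CC1)C(C)=C
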